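# Proposed synthesis of CNP0206652.1 (compound 16)

## Analysis of the target

The target 16 joins two polyketide-type rings through one CH2: C3′ of a 6′-ethyl-4′-hydroxy-5′-methyl-2H-pyran-2-one and C7 of a 2,3-dihydro-1-benzofuran (benzofuran numbering O1, C2, C3, C3a, C4–C7, C7a; primed numbers for the pyranone). The benzene ring is a fully substituted acylphloroglucinol: C4–OH, C5–isobutyryl, C6–OH, C7–CH2 (bridge), C7a–O1 and C3a–C3, with O1 para to the acyl group and both free hydroxyls ortho to it. The only stereocentre is C2 (R, confirmed from the SMILES: O1 > isopropenyl carbon > C3 > H). It carries the isopropenyl group, is bound to O1 and is allylic, and nothing else in the molecule can relay stereochemical information to it, so a reagent or catalyst must set it. The feature the route is built on: O1–C2 is an allylic C–O bond, C3a is the enol α-carbon of a masked cyclohexane-1,3,5-trione, and C3, C2 and the C(CH3)=CH2 group together form one isoprene unit at the oxidation level of a 1,4-dielectrophile that spans the nucleophilic pair C3a/O1 of the dihydrofuran ring. Sensitive groups are the electron-rich polyphenol (oxidants, aerobic base), the allylic aryl ether O1–C2 (ionizable by acid or Pd(0), which would racemize C2), the isopropenyl group (acid moves the double bond into conjugation and on to a benzofuran), the CH2 bridge (retro-Mannich-type cleavage in strong acid) and five acidic OH groups. The difficulties are regiochemical and stereochemical rather than skeletal: C- versus O-alkylation of an ambident phloroglucinol, mono- versus bis-substitution of its two equivalent CH positions, ring closure through the oxygen para to the acyl group and not an ortho oxygen, cross- versus homo-coupling at the bridge, and one isolated stereocentre, all preferably without protecting groups.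

## Retrosynthetic reasoning

**Bridge (C7–CH2 and CH2–C3′).** 16 is cut at both bonds of the bridging CH2 into the dihydrobenzofuran 9, the pyranone 13 and a one-carbon iminium electrophile. Both ring carbons are innate nucleophiles, so no activating group is needed on either partner. The cut is placed last because 9 has exactly one free aromatic carbon (C7), so the union cannot go astray regiochemically, and because it does not touch C2. In the forward direction 13 is aminomethylated to the Mannich base 14, which loses the amine to give the methide 15. C7 of 9 then adds to 15. The reverse order (bridge first, ring second) was not chosen, because the C3′-substituted pyranone enol would then compete as a soft nucleophile in the allylation chemistry of the key step.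

**Key disconnection (C3–C3a and O1–C2 together).** 9 is cut in one operation at the C–C bond and the C–O bond that tie the isoprene unit to the arene, giving phlorisobutyrophenone 3 and the racemic diacetate 7. Both bonds are allylic with respect to the same C5 unit, and the arene supplies carbon and oxygen nucleophiles in a 1,2-relationship, so a Pd-catalysed [3+2] annulation can form both. The cut removes the whole dihydrofuran ring and the only stereocentre, and leaves an achiral, C2v-symmetric precursor that is one step from phloroglucinol. 7 is chosen because only its tertiary acetate is allylic at the start. This fixes the order of events: C-allylation at the CH2 terminus gives the linear acetate 8, whose primary acetate is only then allylic. The forward reaction must then close the ring through the para oxygen and set C2 under ligand control. Because the π-allyl intermediates equilibrate, racemic 7 and the E/Z mixture of 8 are funnelled into one enantiomer of 9.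

**Diacetate 7.** 7 is cut at the vinyl–carbinol bond to hydroxyacetone 4 and vinylmagnesium bromide 5. The addition gives the dimagnesium diolate 6, which is acetylated in the same flask, so the water-soluble diol need not be isolated. The stereocentre of 7 is left racemic on purpose, since it is erased on ionization.

**Acylphloroglucinol 3.** 3 is cut at the aryl–carbonyl bond to phloroglucinol 1 and isobutyryl chloride 2 (Friedel–Crafts acylation). The first acyl group deactivates the ring, so mono-acylation is expected.

**Pyranone 13.** 13 is cut at the lactone C–O bond to the triketo ester 12, and 12 at the C4–C5 bond to the β-keto ester 10 and the N-methoxy-N-methyl amide 11. The γ-carbanion of the dianion of 10 is the reactive site, and it places the 5′-methyl and 6′-ethyl groups without any further alkylation.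

## Alternatives that were turned down

Alternative 1: the textbook, biomimetic route. Disconnection: O1–C2 by opening of a prenyl epoxide, C=C by dehydration. Forward: C-prenylation of 3 to the prenyl compound A1, asymmetric (Shi-type) epoxidation of the prenyl double bond with 5-exo opening by the para oxygen to the tertiary alcohol A2, then dehydration to 9. Turned down because the dioxirane oxidant and an unprotected phloroglucinol are not compatible, so three phenols would have to be protected and freed again. The epoxide can also open in the 6-endo mode at its tertiary carbon, which acid favours. Dehydration of the tertiary alcohol of A2 must give the isopropenyl and not the conjugated isomer, which then aromatizes the dihydrofuran ring. Base-mediated C-prenylation of 3 competes with O- and bis-prenylation. The ring and stereocentre would cost six or seven operations where the chosen key step needs one.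

Alternative 2: skeletal rearrangement by ring contraction. Disconnection: O1–C2 formed by a 1,2-shift of the aryl oxygen in a 2,2-dimethylchroman-3-ol. Forward: chromene annulation of 3 to A3, enantioselective Mn(salen) epoxidation and reductive opening at C4 to the (S)-chromanol A4, then activation of the 3-OH. The aryl oxygen would displace the leaving group with inversion through a bridged oxonium ion, and the ion would collapse with loss of a methyl proton to 9. Turned down because the migrating oxygen is para to the acyl group, so its lone pair is tied up in a vinylogous ester and it is a poor neighbouring group; plain elimination back to A3 would compete. The tertiary cation can also be recaptured instead of losing a proton. The chromene annulation of 3 has the same para/ortho ambiguity as the chosen route. The epoxidation again demands phenol protection. Five to six steps would be spent to reach a ring that is only an isomer of the one needed.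

Alternative 3: Larock-type heteroannulation. Disconnection: the same two bonds (C3–C3a, O1–C2), but with the arene as the electrophile. Forward: iodination of 3 to the iodide A5, then enantioselective Pd-catalysed annulation with isoprene (A6), in which the aryl–Pd adds to the diene and the phenoxide closes the ring on the π-allyl. Turned down because it installs and then removes a halogen at a carbon that is already a strong nucleophile. Polyhydroxylated aryl iodides of this kind are prone to protodeiodination and oxidation under basic Pd conditions. Insertion must distinguish the two double bonds of A6, and the wrong one leads to the 2-methyl-2-vinyl isomer. The elevated temperature typical of such annulations invites re-ionization of the allylic aryl ether and loss of enantiopurity.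

Key step: step 3

Assumption: the (R,R)-configured DACH-phenyl ligand is taken to deliver the (R)-ether, by analogy with phenol cyclizations onto 2-methyl-substituted π-allyl units; should the sense be opposite, the equally available (S,S)-ligand is used and nothing else changes.

## Route

Step 1
Reactants: 1 phloroglucinol (benzene-1,3,5-triol); 2 isobutyryl chloride (2-methylpropanoyl chloride)
Product: 3 phlorisobutyrophenone, 2-methyl-1-(2,4,6-trihydroxyphenyl)propan-1-one
Conditions: AlCl3 (3.5 equiv), CH2Cl2/MeNO2, 0 → 40 °C; ice/1 M HCl
Reagents that add atoms: none
Why: Friedel–Crafts C-acylation of the most electron-rich simple arene; the first acyl group deactivates the ring and is chelated by aluminium, so mono-acylation should prevail.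

Step 2
Reactants: 4 hydroxyacetone (1-hydroxypropan-2-one); 5 vinylmagnesium bromide
Product: 7 rac-2-methylbut-3-ene-1,2-diyl diacetate, via dimagnesium diolate 6 (not isolated)
Conditions: 5 (2.2 equiv), THF, 0 °C → rt; then Ac2O (3 equiv), DMAP (0.1 equiv), 0 °C → rt; aq. NH4Cl
Reagents that add atoms: acetic anhydride, CC(=O)OC(C)=O
Why: Grignard addition: the first equivalent of 5 deprotonates the hydroxyl, the second adds to the chelated ketone, and both magnesium alkoxides of 6 are acetylated in the flask (a standard trapping of tertiary allylic alkoxides); the new stereocentre is racemic on purpose, because step 3 erases it.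

Step 3
Reactants: 3 phlorisobutyrophenone (2.5 equiv, excess recovered); 7 rac-2-methylbut-3-ene-1,2-diyl diacetate
Product: 9 1-[(2R)-4,6-dihydroxy-2-(prop-1-en-2-yl)-2,3-dihydro-1-benzofuran-5-yl]-2-methylpropan-1-one, via linear allylic acetate 8 (not isolated)
Conditions: Pd2(dba)3·CHCl3 (2.5 mol %), (R,R)-DACH-phenyl ligand N,N′-[(1R,2R)-cyclohexane-1,2-diyl]bis[2-(diphenylphosphanyl)benzamide] (7.5 mol %), Et3N (2.5 equiv), degassed THF, 0 °C → rt, slow addition of 7
Reagents that add atoms: none
Why: Tsuji–Trost cascade: Pd(0)–ligand ionizes the tertiary allylic acetate of either enantiomer of 7 (the primary acetate is not yet allylic, so the order of events is fixed) to a 1,1-disubstituted π-allyl, and the triethylammonium phenoxide of 3 attacks its unsubstituted CH2 terminus through the enolic carbon C3 to give 8 as an E/Z mixture, since O-allylation of this acidic phenol is reversible under Pd(0) and C-allylation is not. The primary acetate of 8 is now allylic and ionizes to a 2-methyl-π-allyl, whose internal terminus is attacked anti to palladium by the C4 phenoxide oxygen. This closes the dihydrofuran ring in the 5-exo mode (O1–C2); attack at the CH2 terminus would be a strained 7-endo closure. The closest known reaction types are the Pd-catalysed [3+2] annulation of cyclic 1,3-dicarbonyl C,O-bis-nucleophiles with butenediyl diesters to 2-vinyl-2,3-dihydrofurans and the asymmetric Pd/DACH-phenyl cyclization of 2-(4-acyloxy-3-methylbut-2-enyl)phenols to 2-isopropenyl-2,3-dihydrobenzofurans. C2 is set by the ligand in the C–O bond-forming step: the diastereomeric π-allyl complexes interconvert by π–σ–π exchange through the unsubstituted CH2 terminus faster than they cyclize, so both enantiomers of 7, both alkene isomers of 8 and both allyl faces should funnel into (R)-9 (Curtin–Hammett control). Mono- over bis-annulation is secured by the excess of C2v-symmetric 3 and slow addition of 7, and closure through the para oxygen by the fact that C4–OH is the most acidic hydroxyl (a vinylogous acid) while both ortho hydroxyls are locked in hydrogen bonds to the ketone. Kinetic control is required because the product is itself an allylic aryl ether; low temperature and a stop at full consumption of 8 should keep re-ionization negligible.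

Step 4
Reactants: 10 methyl 3-oxopentanoate; 11 N-methoxy-N-methylpropanamide
Product: 12 methyl 4-methyl-3,5-dioxoheptanoate (racemic, keto–enol mixture)
Conditions: LDA (2.2 equiv), THF, −78 → 0 °C; then 11, −78 → 0 °C; aq. NH4Cl/HCl to pH 3
Reagents that add atoms: none
Why: γ-Acylation of a β-keto ester dianion (Claisen-type): the C4 carbanion is the more reactive site, and the N-methoxy-N-methyl amide gives a chelated tetrahedral intermediate that survives until work-up, which should prevent over-addition and proton transfer from the more acidic product.

Step 5
Reactants: 12 methyl 4-methyl-3,5-dioxoheptanoate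
Product: 13 6-ethyl-4-hydroxy-5-methyl-2H-pyran-2-one
Conditions: DBU (1.2 equiv), toluene, reflux; then 1 M HCl
Reagents that add atoms: none
Why: Lactonization of a 3,5-dioxo ester: the enol oxygen of the C5 ketone attacks the ester with loss of methanol, driven by formation of the 4-hydroxy-2-pyranone; the stereocentre of 12 disappears.

Step 6
Reactants: 9 1-[(2R)-4,6-dihydroxy-2-(prop-1-en-2-yl)-2,3-dihydro-1-benzofuran-5-yl]-2-methylpropan-1-one; 13 6-ethyl-4-hydroxy-5-methyl-2H-pyran-2-one
Product: 16 6-ethyl-4-hydroxy-3-{[(2R)-4,6-dihydroxy-5-(2-methylpropanoyl)-2-(prop-1-en-2-yl)-2,3-dihydro-1-benzofuran-7-yl]methyl}-5-methyl-2H-pyran-2-one (target), via Mannich base 14 (not isolated), via pyranone methide 15 (not isolated)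
Conditions: 13, Me2N+=CH2 I− (1.05 equiv), CHCl3, rt; then 9 (1.0 equiv), 45 °C, Ar
Reagents that add atoms: N,N-dimethylmethyleneiminium iodide (Eschenmoser's salt), C=[N+](C)C.[I-]
Why: Mannich reaction at C3′ of 13 gives 14, which loses dimethylamine on warming to the methide 15; the only free aromatic carbon of 9 (C7) adds to 15 in a conjugate, Friedel–Crafts-type step, and the mild, nearly neutral conditions should leave the isopropenyl group and C2 untouched.

## Compound list

1 | phloroglucinol (benzene-1,3,5-triol) | Oc1cc(O)cc(O)c1 | starting material
2 | isobutyryl chloride (2-methylpropanoyl chloride) | CC(C)C(Cl)=O | starting material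
3 | phlorisobutyrophenone, 2-methyl-1-(2,4,6-trihydroxyphenyl)propan-1-one | CC(C)C(=O)c1c(O)cc(O)cc1O | intermediate
4 | hydroxyacetone (1-hydroxypropan-2-one) | CC(=O)CO | starting material
5 | vinylmagnesium bromide | C=C[Mg]Br | starting material
6 | bis(bromomagnesium) 2-methylbut-3-ene-1,2-diolate (racemic) | C=CC(C)(O[Mg]Br)CO[Mg]Br | intermediate (not isolated)
7 | rac-2-methylbut-3-ene-1,2-diyl diacetate | CC(=O)OCC(C)(OC(C)=O)C=C | intermediate
8 | (E)-4-[2,4,6-trihydroxy-3-(2-methylpropanoyl)phenyl]-2-methylbut-2-en-1-yl acetate (expected as an E/Z mixture, E drawn) | CC(C)C(=O)c1c(O)cc(O)c(C/C=C(\C)COC(C)=O)c1O | intermediate (not isolated)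
9 | 1-[(2R)-4,6-dihydroxy-2-(prop-1-en-2-yl)-2,3-dihydro-1-benzofuran-5-yl]-2-methylpropan-1-one | C=C(C)[C@H]1Cc2c(O)c(C(=O)C(C)C)c(O)cc2O1 | intermediate
10 | methyl 3-oxopentanoate | CCC(=O)CC(=O)OC | starting material
11 | N-methoxy-N-methylpropanamide | CCC(=O)N(C)OC | starting material
12 | methyl 4-methyl-3,5-dioxoheptanoate (racemic) | CCC(=O)C(C)C(=O)CC(=O)OC | intermediate
13 | 6-ethyl-4-hydroxy-5-methyl-2H-pyran-2-one | CCc1oc(=O)cc(O)c1C | intermediate
14 | 3-[(dimethylamino)methyl]-6-ethyl-4-hydroxy-5-methyl-2H-pyran-2-one | CCc1oc(=O)c(CN(C)C)c(O)c1C | intermediate (not isolated)
15 | 6-ethyl-5-methyl-3-methylidene-2H-pyran-2,4(3H)-dione | CCC1=C(C)C(=O)C(=C)C(=O)O1 | intermediate (not isolated)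
16 | 6-ethyl-4-hydroxy-3-{[(2R)-4,6-dihydroxy-5-(2-methylpropanoyl)-2-(prop-1-en-2-yl)-2,3-dihydro-1-benzofuran-7-yl]methyl}-5-methyl-2H-pyran-2-one | C=C(C)[C@H]1Cc2c(O)c(C(=O)C(C)C)c(O)c(Cc3c(O)c(C)c(CC)oc3=O)c2O1 | target

## Step count and risk

Total step count: 6. Longest linear sequence: 3 steps (1 → 3 → 9 → 16; the branches from 4 and from 10 are equally long).

Least certain steps:

**Step 3 (key step).** Most likely to go wrong:
- over-allylation, because the product still has a nucleophilic C7 and the starting phenol has two equivalent carbons, so a second π-allyl can be captured intermolecularly;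
- closure through an ortho oxygen instead of the para oxygen;
- loss of enantiopurity by re-ionization of the allylic aryl ether of the product under Pd(0);
- β-hydride loss from the π-allyl to a diene, or sluggish ionization of one enantiomer of 7 by the chiral catalyst.

Fallback (sets out from 3, comes back to the route at 8): the two bond formations are separated, so that the enantio-determining step is purely intramolecular. Pd(PPh3)4-catalysed 1,4-opening of commercial 2-methyl-2-vinyloxirane by the phenoxide carbon of 3 in THF would give the allylic alcohol (E)-1-[2,4,6-trihydroxy-3-(4-hydroxy-3-methylbut-2-en-1-yl)phenyl]-2-methylpropan-1-one F1. Immobilized Candida antarctica lipase B with vinyl acetate would acetylate only the primary aliphatic hydroxyl of F1 and leave the phenols free, giving 8, which is now isolated. 8 would then be cyclized to 9 with the same Pd/DACH-phenyl catalyst and Et3N in CH2Cl2 at low temperature, where no intermolecular allylation competes.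

**Step 6.** Most likely to go wrong: homo-coupling, because the methide 15 can be captured by a second molecule of 13 instead of by 9, and the iminium salt can aminomethylate 9 directly and lead to the symmetric bis-benzofuranyl methane; slow acid-promoted isomerization of the isopropenyl group by the ammonium iodide formed is a lesser concern.

Fallback (sets out from 9, comes back at 16): the one-carbon unit is attached to the arene first at the aldehyde oxidation level, which rules out homo-coupling. Vilsmeier–Haack formylation of 9 (POCl3, DMF, MeCN, 0 °C; aq. NaOAc) would give (2R)-4,6-dihydroxy-5-(2-methylpropanoyl)-2-(prop-1-en-2-yl)-2,3-dihydro-1-benzofuran-7-carbaldehyde F2. A three-component reductive alkylation of 13 with F2, catalytic L-proline and diethyl 2,6-dimethyl-1,4-dihydropyridine-3,5-dicarboxylate at rt would pass through the Knoevenagel adduct 3-{[(2R)-4,6-dihydroxy-5-(2-methylpropanoyl)-2-(prop-1-en-2-yl)-2,3-dihydro-1-benzofuran-7-yl]methylidene}-6-ethyl-5-methyl-2H-pyran-2,4(3H)-dione F3, which is reduced in the flask by hydride transfer to 16.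

**Step 4.** Most likely to go wrong: incomplete dianion formation at the more hindered, secondary γ-carbon, proton transfer between dianion and amide, and O- instead of C-acylation, all of which lower the conversion to 12.

Fallback (sets out from 10, comes back at 12): the acylation is moved from strongly basic to neutral conditions. Silylation of 10 (Me3SiCl, Et3N) would give methyl 3-(trimethylsilyloxy)pent-2-enoate F4. Deprotonation with LDA and a second silylation at −78 °C would give 1-methoxy-1,3-bis(trimethylsilyloxy)penta-1,3-diene F5. The terminal carbon of F5 would then be acylated by propanoyl chloride in CH2Cl2 (−78 °C → rt) in a Mukaiyama-type reaction and, after aqueous work-up, should deliver 12.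

## Further compounds

F1 | step 3 | (E)-1-[2,4,6-trihydroxy-3-(4-hydroxy-3-methylbut-2-en-1-yl)phenyl]-2-methylpropan-1-one | CC(C)C(=O)c1c(O)cc(O)c(C/C=C(\C)CO)c1O
F2 | step 6 | (2R)-4,6-dihydroxy-5-(2-methylpropanoyl)-2-(prop-1-en-2-yl)-2,3-dihydro-1-benzofuran-7-carbaldehyde | C=C(C)[C@H]1Cc2c(O)c(C(=O)C(C)C)c(O)c(C=O)c2O1
F3 | step 6 | 3-{[(2R)-4,6-dihydroxy-5-(2-methylpropanoyl)-2-(prop-1-en-2-yl)-2,3-dihydro-1-benzofuran-7-yl]methylidene}-6-ethyl-5-methyl-2H-pyran-2,4(3H)-dione | C=C(C)[C@H]1Cc2c(O)c(C(=O)C(C)C)c(O)c(C=C3C(=O)OC(CC)=C(C)C3=O)c2O1
F4 | step 4 | methyl 3-(trimethylsilyloxy)pent-2-enoate | CCC(=CC(=O)OC)O[Si](C)(C)C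
F5 | step 4 | 1-methoxy-1,3-bis(trimethylsilyloxy)penta-1,3-diene | CC=C(O[Si](C)(C)C)C=C(OC)O[Si](C)(C)C
A1 | alternative 1 | 2-methyl-1-[2,4,6-trihydroxy-3-(3-methylbut-2-en-1-yl)phenyl]propan-1-one | CC(C)C(=O)c1c(O)cc(O)c(CC=C(C)C)c1O
A2 | alternative 1 | 1-[(2R)-4,6-dihydroxy-2-(2-hydroxypropan-2-yl)-2,3-dihydro-1-benzofuran-5-yl]-2-methylpropan-1-one | CC(C)(O)[C@H]1Cc2c(O)c(C(=O)C(C)C)c(O)cc2O1
A3 | alternative 2 | 1-(5,7-dihydroxy-2,2-dimethyl-2H-chromen-6-yl)-2-methylpropan-1-one | CC(C)C(=O)c1c(O)cc2OC(C)(C)C=Cc2c1O
A4 | alternative 2 | 1-[(3S)-3,5,7-trihydroxy-2,2-dimethyl-3,4-dihydro-2H-chromen-6-yl]-2-methylpropan-1-one | CC(C)C(=O)c1c(O)cc2OC(C)(C)[C@@H](O)Cc2c1O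
A5 | alternative 3 | 1-(2,4,6-trihydroxy-3-iodophenyl)-2-methylpropan-1-one | CC(C)C(=O)c1c(O)cc(O)c(I)c1O
A6 | alternative 3 | isoprene (2-methylbuta-1,3-diene; reagent of the alternative, not made) | C=CC(C)=C
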